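**Retrosynthetic overview**
- The acrolein unit is unveiled last by oxidation of a 2-substituted allylic alcohol; the tiglate and the (1R)-carbinol come from a 5-acetyl group (asymmetric transfer hydrogenation, then esterification), and the C3 acetate from the C3 alcohol.
- Key disconnection C2–C3: the dihydrofuran ring (O1, C2, C3, C3a, C7a) is the only ring that is made (the benzene ring is bought). It is closed by a Norrish–Yang-type photocyclization of a 2-(allyloxy)benzaldehyde, an isomerization that creates the C3 carbinol and both ring stereocentres and leaves the 1,1-disubstituted alkene in place.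
- Enabling feature: the formyl carbon (future C3) on C3a is ortho to the ether oxygen O1 on C7a, so the excited C=O oxygen reaches the O1–CH2 hydrogens (future C2–H; allylic and α-oxygenated) through a seven-membered transition state. The C3a–C7a edge of the benzene ring then holds the ketyl and allyl radical centres next to each other.
- Absolute configuration at C2/C3 comes from an acylative kinetic resolution of the racemic trans alcohol (half of the material is given up here); C1′ is set by catalyst control in the ketone reduction.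
- The photosubstrate comes from Mitsunobu etherification of 5-acetyl-2-hydroxybenzaldehyde with mono-silylated 2-methylidenepropane-1,3-diol.

Key step: step 3

Remark on the chemistry: the SMILES is read as the (2S,3R), i.e. 2,3-trans, dihydrobenzofuran with a (1R) side chain and an (E)-2-methylbut-2-enoate (tiglate); 5-acetyl-2-hydroxybenzaldehyde is taken as a catalogue compound.

Step 1
Reactants: 1 2-methylidenepropane-1,3-diol
Product: 2 2-({[tert-butyl(dimethyl)silyl]oxy}methyl)prop-2-en-1-ol
Conditions: NaH (1.0 equiv), THF, 0 °C to rt; then TBSCl (1.0 equiv)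
Reagents that add atoms: tert-butyl(chloro)dimethylsilane (TBSCl), CC(C)(C)[Si](C)(C)Cl
Why: O-silylation of the monosodium alkoxide of a symmetrical diol (silyl ether formation), which should stop at the mono-ether because the sparingly soluble monoalkoxide is silylated before a second deprotonation can occur; no stereocentre is involved.

Step 2
Reactants: 2 2-({[tert-butyl(dimethyl)silyl]oxy}methyl)prop-2-en-1-ol; 3 5-acetyl-2-hydroxybenzaldehyde
Product: 4 5-acetyl-2-{[2-({[tert-butyl(dimethyl)silyl]oxy}methyl)prop-2-en-1-yl]oxy}benzaldehyde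
Conditions: PPh3, DIAD, THF, 0 °C to rt
Reagents that add atoms: none
Why: Mitsunobu etherification of an acidic phenol (acyl groups ortho and para) with a primary allylic alcohol; direct and allylically transposed displacement give the same ether, and no stereocentre is formed.

Step 3
Reactants: 4 5-acetyl-2-{[2-({[tert-butyl(dimethyl)silyl]oxy}methyl)prop-2-en-1-yl]oxy}benzaldehyde
Product: 6 racemic trans alcohol 1-[(2RS,3SR)-2-(3-{[tert-butyl(dimethyl)silyl]oxy}prop-1-en-2-yl)-3-hydroxy-2,3-dihydro-1-benzofuran-5-yl]ethan-1-one, via triplet 1,5-biradical 5 (not isolated)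
Conditions: hν (365 nm, Pyrex), degassed MeCN (0.01 M), rt; chromatography to remove the cis isomer
Reagents that add atoms: none
Why: Excitation of the formyl chromophore (n,π* triplet after intersystem crossing) lets the carbonyl oxygen abstract one of the O1–CH2 hydrogens, which are δ to the carbonyl carbon and both allylic and α-oxygenated, through a seven-membered transition state (1,6-hydrogen transfer), giving triplet 1,5-biradical 5 (ketyl at C3, 1-aryloxyallyl radical at C2); after spin inversion the two radical centres combine to the C2–C3 bond. The closest known reaction type is the Norrish–Yang-type photocyclization of 2-alkoxybenzaldehydes and 2-alkoxyphenyl ketones to 2,3-dihydrobenzofuran-3-ols by δ-hydrogen abstraction. The one ring closed, the dihydrofuran ring, forms by radical–radical combination within the tethered 1,5-biradical, with O1 and the C3a–C7a bond keeping the two centres within bonding distance. C2 and C3 are created together: in the nearly flat ring being formed the bulky 1-(silyloxymethyl)vinyl group on C2 should avoid eclipsing the solvated C3 hydroxyl, so the 2,3-trans alcohol is expected as the major isomer (acetonitrile hydrogen-bonds to the ketyl OH and so disfavours a cis-directing internal hydrogen bond), and with no chiral element present it forms as the racemate. The step needs site-selective hydrogen transfer, secured because only the O1–CH2 hydrogens can reach the formyl oxygen (the CH2OSi hydrogens would need a nine-membered transition state and the acetyl oxygen has no hydrogen within reach), and closure at C2 rather than at the terminal CH2 of the allyl radical, which would give a seven-membered cyclic enol ether. The 1,1-disubstituted alkene should survive because its triplet lies above that of the aryl aldehyde, so it is not sensitized.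

Step 4
Reactants: 6 racemic trans alcohol 1-[(2RS,3SR)-2-(3-{[tert-butyl(dimethyl)silyl]oxy}prop-1-en-2-yl)-3-hydroxy-2,3-dihydro-1-benzofuran-5-yl]ethan-1-one
Product: 7 1-[(2S,3R)-2-(3-{[tert-butyl(dimethyl)silyl]oxy}prop-1-en-2-yl)-3-hydroxy-2,3-dihydro-1-benzofuran-5-yl]ethan-1-one
Conditions: (R)-benzotetramisole ((R)-BTM, 5 mol%), (iPrCO)2O (0.6 equiv), iPr2NEt, Na2SO4, CHCl3, 0 °C, run to just past half conversion; chromatography
Reagents that add atoms: none
Why: Acylative kinetic resolution by enantioselective acyl transfer (chiral isothiourea catalysis): the N-acyl isothiouronium from (R)-BTM stacks on the carbinol aryl ring and acylates benzylic alcohols with the spatial sense of (R)-1-arylalkanols, which here is the (3S) carbinol, so the (2R,3S) enantiomer should be esterified and the (2S,3R) alcohol left behind, fixing the absolute configuration of C2 and C3 together because the two are already locked trans.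

Step 5
Reactants: 7 1-[(2S,3R)-2-(3-{[tert-butyl(dimethyl)silyl]oxy}prop-1-en-2-yl)-3-hydroxy-2,3-dihydro-1-benzofuran-5-yl]ethan-1-one
Product: 8 (2S,3R)-5-acetyl-2-(3-{[tert-butyl(dimethyl)silyl]oxy}prop-1-en-2-yl)-2,3-dihydro-1-benzofuran-3-yl acetate
Conditions: Ac2O, pyridine, DMAP (cat.), CH2Cl2, 0 °C to rt
Reagents that add atoms: acetic anhydride, CC(=O)OC(C)=O
Why: DMAP-catalysed O-acetylation of the secondary benzylic alcohol, which takes place at oxygen and so leaves C3 and C2 unchanged.

Step 6
Reactants: 8 (2S,3R)-5-acetyl-2-(3-{[tert-butyl(dimethyl)silyl]oxy}prop-1-en-2-yl)-2,3-dihydro-1-benzofuran-3-yl acetate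
Product: 9 (2S,3R)-2-(3-{[tert-butyl(dimethyl)silyl]oxy}prop-1-en-2-yl)-5-[(1R)-1-hydroxyethyl]-2,3-dihydro-1-benzofuran-3-yl acetate
Conditions: RuCl[(R,R)-TsDPEN](p-cymene) (1 mol%), HCO2H/Et3N (5:2), CH2Cl2, rt
Reagents that add atoms: none
Why: Noyori asymmetric transfer hydrogenation of the aryl methyl ketone, in which the (R,R)-TsDPEN ruthenium hydride delivers hydrogen through the six-membered N–H/Ru–H transition state in the sense that turns acetophenones into (R)-1-arylethanols, so C1′ is set as (R) by the catalyst while acetate, silyl ether and alkene are not reduced (the aldehyde has already been consumed in step 3).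

Step 7
Reactants: 9 (2S,3R)-2-(3-{[tert-butyl(dimethyl)silyl]oxy}prop-1-en-2-yl)-5-[(1R)-1-hydroxyethyl]-2,3-dihydro-1-benzofuran-3-yl acetate
Product: 10 (1R)-1-[(2S,3R)-3-(acetyloxy)-2-(3-{[tert-butyl(dimethyl)silyl]oxy}prop-1-en-2-yl)-2,3-dihydro-1-benzofuran-5-yl]ethyl (2E)-2-methylbut-2-enoate
Conditions: tiglic acid, DCC, DMAP (cat.), CH2Cl2, 0 °C to rt
Reagents that add atoms: (2E)-2-methylbut-2-enoic acid (tiglic acid), C/C=C(\C)C(=O)O
Why: Steglich esterification (carbodiimide activation, DMAP acyl transfer), an O-acylation that leaves C1′ untouched and brings in the (E)-alkene from tiglic acid; the free acid is used rather than the acid chloride to avoid a vinylketene that would give the deconjugated ester.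

Step 8
Reactants: 10 (1R)-1-[(2S,3R)-3-(acetyloxy)-2-(3-{[tert-butyl(dimethyl)silyl]oxy}prop-1-en-2-yl)-2,3-dihydro-1-benzofuran-5-yl]ethyl (2E)-2-methylbut-2-enoate
Product: 11 (1R)-1-[(2S,3R)-3-(acetyloxy)-2-(3-hydroxyprop-1-en-2-yl)-2,3-dihydro-1-benzofuran-5-yl]ethyl (2E)-2-methylbut-2-enoate
Conditions: HF·pyridine, pyridine, THF, 0 °C to rt
Reagents that add atoms: none
Why: Fluoride-induced cleavage of the primary silyl ether (Si–F bond formation), buffered with pyridine so that the two esters on alkoxy-activated benzylic carbons are not ionised; the stereocentres are untouched.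

Step 9
Reactants: 11 (1R)-1-[(2S,3R)-3-(acetyloxy)-2-(3-hydroxyprop-1-en-2-yl)-2,3-dihydro-1-benzofuran-5-yl]ethyl (2E)-2-methylbut-2-enoate
Product: 12 (1R)-1-[(2S,3R)-3-(acetyloxy)-2-(3-oxoprop-1-en-2-yl)-2,3-dihydro-1-benzofuran-5-yl]ethyl (2E)-2-methylbut-2-enoate (CNP0294391.1)
Conditions: MnO2 (activated, excess), CH2Cl2, rt
Reagents that add atoms: none
Why: MnO2 oxidation of a primary allylic alcohol to the enal, a neutral heterogeneous oxidation placed last so that the conjugate-addition-prone 2-substituted acrolein, which sits next to an aryl allyl ether, never meets nucleophilic amines; no stereocentre is formed or disturbed.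

**Compound list**
1 | 2-methylidenepropane-1,3-diol | C=C(CO)CO | starting material
2 | 2-({[tert-butyl(dimethyl)silyl]oxy}methyl)prop-2-en-1-ol | C=C(CO)CO[Si](C)(C)C(C)(C)C | intermediate
3 | 5-acetyl-2-hydroxybenzaldehyde | CC(=O)c1ccc(O)c(C=O)c1 | starting material
4 | 5-acetyl-2-{[2-({[tert-butyl(dimethyl)silyl]oxy}methyl)prop-2-en-1-yl]oxy}benzaldehyde | CC(=O)c1ccc(OCC(=C)CO[Si](C)(C)C(C)(C)C)c(C=O)c1 | intermediate
5 | triplet 1,5-biradical of 4 (hydroxybenzyl radical at C3, 1-aryloxyallyl radical at C2) | CC(=O)c1ccc(O[CH]C(=C)CO[Si](C)(C)C(C)(C)C)c([CH]O)c1 | intermediate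
6 | 1-[(2RS,3SR)-2-(3-{[tert-butyl(dimethyl)silyl]oxy}prop-1-en-2-yl)-3-hydroxy-2,3-dihydro-1-benzofuran-5-yl]ethan-1-one (racemic trans alcohol, both enantiomers given) | C=C(CO[Si](C)(C)C(C)(C)C)[C@@H]1Oc2ccc(C(C)=O)cc2[C@H]1O.C=C(CO[Si](C)(C)C(C)(C)C)[C@H]1Oc2ccc(C(C)=O)cc2[C@@H]1O | intermediate
7 | 1-[(2S,3R)-2-(3-{[tert-butyl(dimethyl)silyl]oxy}prop-1-en-2-yl)-3-hydroxy-2,3-dihydro-1-benzofuran-5-yl]ethan-1-one | C=C(CO[Si](C)(C)C(C)(C)C)[C@@H]1Oc2ccc(C(C)=O)cc2[C@H]1O | intermediate
8 | (2S,3R)-5-acetyl-2-(3-{[tert-butyl(dimethyl)silyl]oxy}prop-1-en-2-yl)-2,3-dihydro-1-benzofuran-3-yl acetate | C=C(CO[Si](C)(C)C(C)(C)C)[C@@H]1Oc2ccc(C(C)=O)cc2[C@H]1OC(C)=O | intermediate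
9 | (2S,3R)-2-(3-{[tert-butyl(dimethyl)silyl]oxy}prop-1-en-2-yl)-5-[(1R)-1-hydroxyethyl]-2,3-dihydro-1-benzofuran-3-yl acetate | C=C(CO[Si](C)(C)C(C)(C)C)[C@@H]1Oc2ccc([C@@H](C)O)cc2[C@H]1OC(C)=O | intermediate
10 | (1R)-1-[(2S,3R)-3-(acetyloxy)-2-(3-{[tert-butyl(dimethyl)silyl]oxy}prop-1-en-2-yl)-2,3-dihydro-1-benzofuran-5-yl]ethyl (2E)-2-methylbut-2-enoate | C=C(CO[Si](C)(C)C(C)(C)C)[C@@H]1Oc2ccc([C@@H](C)OC(=O)/C(C)=C/C)cc2[C@H]1OC(C)=O | intermediate
11 | (1R)-1-[(2S,3R)-3-(acetyloxy)-2-(3-hydroxyprop-1-en-2-yl)-2,3-dihydro-1-benzofuran-5-yl]ethyl (2E)-2-methylbut-2-enoate | C=C(CO)[C@@H]1Oc2ccc([C@@H](C)OC(=O)/C(C)=C/C)cc2[C@H]1OC(C)=O | intermediate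
12 | (1R)-1-[(2S,3R)-3-(acetyloxy)-2-(3-oxoprop-1-en-2-yl)-2,3-dihydro-1-benzofuran-5-yl]ethyl (2E)-2-methylbut-2-enoate | C=C(C=O)[C@@H]1Oc2ccc([C@@H](C)OC(=O)/C(C)=C/C)cc2[C@H]1OC(C)=O | target

Total step count: 9. Longest linear sequence: 9 steps (1 to 12; 3 enters in step 2).

**Steps most likely to fail**

1. Step 3. What may go wrong: poor face selectivity in the collapse of the biradical, so that too much of the material ends up as the cis alcohol (a second leak is ring closure at the far terminus of the allyl radical). Fallback, setting out from 4 and coming back at 6: the photocyclization is run as before and the cis isomer, racemic cis alcohol 1-[(2RS,3RS)-2-(3-{[tert-butyl(dimethyl)silyl]oxy}prop-1-en-2-yl)-3-hydroxy-2,3-dihydro-1-benzofuran-5-yl]ethan-1-one F1, is kept instead of discarded. Mitsunobu inversion at C3 with 4-nitrobenzoic acid (PPh3, DIAD, toluene, 0 °C) should give the racemic trans ester (2RS,3SR)-5-acetyl-2-(3-{[tert-butyl(dimethyl)silyl]oxy}prop-1-en-2-yl)-2,3-dihydro-1-benzofuran-3-yl 4-nitrobenzoate F2, and methanolysis (K2CO3, MeOH, 0 °C) returns the racemic trans alcohol 6. This corrects the stereochemistry by a stereospecific substitution instead of relying on the intrinsic preference of the ring closure; elimination to the benzofuran is the side reaction to watch in the inversion.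

2. Step 4. What may go wrong: insufficient discrimination between the enantiomers in the acyl transfer, because the carbinol is ring-fused and flanked by a substituted carbon. Fallback, setting out from 6 and coming back at 7: covalent resolution. Steglich esterification of 6 with (2S)-2-methoxy-2-phenylacetic acid (DCC, DMAP cat., CH2Cl2) gives two diastereomeric esters, the wanted (2S,3R)-5-acetyl-2-(3-{[tert-butyl(dimethyl)silyl]oxy}prop-1-en-2-yl)-2,3-dihydro-1-benzofuran-3-yl (2S)-2-methoxy-2-phenylacetate F3 and its (2R,3S) ring diastereomer (2R,3S)-5-acetyl-2-(3-{[tert-butyl(dimethyl)silyl]oxy}prop-1-en-2-yl)-2,3-dihydro-1-benzofuran-3-yl (2S)-2-methoxy-2-phenylacetate F4. They are separated by chromatography or crystallization, and methanolysis of F3 (K2CO3, MeOH, 0 °C) gives 7.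

3. Step 6. What may go wrong: solvolysis of the alkoxy-activated benzylic acetate in the formic acid medium, or slow and poorly face-selective hydride transfer to the electron-rich ketone. Fallback, setting out from 8 and coming back at 9: Corey–Bakshi–Shibata reduction with (S)-2-methyl-CBS-oxazaborolidine (cat.) and catecholborane in toluene at −78 °C. This is a reagent-controlled borane reduction under aprotic, non-acidic conditions, which should give the same (R)-carbinol 9 directly; catecholborane at low temperature should not hydroborate the 1,1-disubstituted alkene. No new compound is made.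

Further compounds
F1 | step 3 | 1-[(2RS,3RS)-2-(3-{[tert-butyl(dimethyl)silyl]oxy}prop-1-en-2-yl)-3-hydroxy-2,3-dihydro-1-benzofuran-5-yl]ethan-1-one (racemic cis alcohol) | C=C(CO[Si](C)(C)C(C)(C)C)[C@@H]1Oc2ccc(C(C)=O)cc2[C@@H]1O.C=C(CO[Si](C)(C)C(C)(C)C)[C@H]1Oc2ccc(C(C)=O)cc2[C@H]1O
F2 | step 3 | (2RS,3SR)-5-acetyl-2-(3-{[tert-butyl(dimethyl)silyl]oxy}prop-1-en-2-yl)-2,3-dihydro-1-benzofuran-3-yl 4-nitrobenzoate (racemic trans ester) | C=C(CO[Si](C)(C)C(C)(C)C)[C@@H]1Oc2ccc(C(C)=O)cc2[C@H]1OC(=O)c1ccc([N+](=O)[O-])cc1.C=C(CO[Si](C)(C)C(C)(C)C)[C@H]1Oc2ccc(C(C)=O)cc2[C@@H]1OC(=O)c1ccc([N+](=O)[O-])cc1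
F3 | step 4 | (2S,3R)-5-acetyl-2-(3-{[tert-butyl(dimethyl)silyl]oxy}prop-1-en-2-yl)-2,3-dihydro-1-benzofuran-3-yl (2S)-2-methoxy-2-phenylacetate | C=C(CO[Si](C)(C)C(C)(C)C)[C@@H]1Oc2ccc(C(C)=O)cc2[C@H]1OC(=O)[C@@H](OC)c1ccccc1
F4 | step 4 | (2R,3S)-5-acetyl-2-(3-{[tert-butyl(dimethyl)silyl]oxy}prop-1-en-2-yl)-2,3-dihydro-1-benzofuran-3-yl (2S)-2-methoxy-2-phenylacetate | C=C(CO[Si](C)(C)C(C)(C)C)[C@H]1Oc2ccc(C(C)=O)cc2[C@@H]1OC(=O)[C@@H](OC)c1ccccc1
F0 | step 6 | none | none
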